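**Plan**

Numbering (longipinane) is used for the target and all tricyclic compounds: C1 ketone, C2=C3(Me), bridgeheads C4 and C11, one-carbon bridges C5 (H) and C10 (Me), C6 = CMe2, C7(O)–C8H2–C9(O).
Cuts: the two ester C–O bonds; C8–C9 (aldol, opens the seven-membered ring); C5=C6 (olefination of a cyclobutanone); C4–C10 and C5–C11 (ketene–alkene [2+2]); C1–C2 (vinylogous aldol); C10=C11 (Wittig).
Forward: acyclic C10 chain, then cyclobutane and six-membered ring together ([2+2]), then the C5 arm, the enone, the seven-membered ring (C8–C9), and last the C7 and C9 esters.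
Stereochemistry: the C1 carbinol comes from a catalytic asymmetric vinylogous aldol; it steers the [2+2] through A(1,3) strain, which fixes C4, C10 and C11, and is then oxidised away. C5 is set by hydride delivery to the open face, C9 by catalyst control in the ring closure, and C7 by intramolecular hydride transfer from the C9 oxygen, which also tells the two oxygens apart.
Enabling feature: on the cyclobutane (C4–C5–C11–C10) the C10 formyl arm and the C5 CMe2–acetyl arm are locked cis on the face remote from the enone ring, roughly 2.5 Å apart by pinane geometry. The acetyl group can enolise only at C8 (C6 is quaternary) and the C9 formyl group has no α-hydrogen, so a single aldol mode exists and it closes the seven-membered ring of a bicyclo[4.1.1]octane.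

Key step: step 13

Remark: the sense of induction of the chiral catalyst in step 3 is taken from its known behaviour; if a first run shows the opposite sense, the antipodal catalyst is used and nothing else changes. The enantiomer of the catalyst in step 13 is chosen, from a first run, so that the (9R)-alcohol 20 is formed. Bicyclic intermediates are numbered as bicyclo[3.1.1]heptanes with C6 and C7 as the one-carbon bridges.

**Route**

Step 1
Reactants: 1 1-[(tert-butyldimethylsilyl)oxy]propan-2-one
Product: 2 (E)-4-[(tert-butyldimethylsilyl)oxy]-3-methylbut-2-enal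
Conditions: Ph3P=CHCHO, toluene, 90 °C; chromatography to remove the minor Z isomer
Reagents that add atoms: (triphenylphosphoranylidene)acetaldehyde, O=CC=P(c1ccccc1)(c1ccccc1)c1ccccc1
Why: Wittig olefination of an activated α-silyloxy ketone by a stabilised formyl ylide should give the trisubstituted enal with the formyl group trans to the larger CH2OSi group (E).

Step 2
Reactants: 3 methyl 3-methylbut-2-enoate
Product: 4 silyl dienol ether of 3
Conditions: LiN(i-Pr)2, THF/DMPU, −78 °C; TBSCl
Reagents that add atoms: tert-butyldimethylsilyl chloride, CC(C)(C)[Si](C)(C)Cl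
Why: γ-deprotonation and O-silylation of the senecioate gives the cross-conjugated silyl ketene acetal (dienolate silylation), used as obtained since its geometry is lost in the next step.

Step 3
Reactants: 2 (E)-4-[(tert-butyldimethylsilyl)oxy]-3-methylbut-2-enal, 4 silyl dienol ether
Product: 5 methyl (2E,5S,6E)-8-silyloxy-5-hydroxy-3,7-dimethylocta-2,6-dienoate
Conditions: SiCl4 (1.1 equiv), chiral bisphosphoramide derived from N,N'-dimethyl-1,1'-binaphthyl-2,2'-diamine (5 mol%, the antipode directing Si-face attack), CH2Cl2, −78 °C; aq. NaHCO3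
Reagents that add atoms: none
Why: In this Lewis base-activated vinylogous Mukaiyama aldol the dienolate should attack through its γ-carbon only, and the phosphoramide-bound trichlorosilyl cation that activates the enal sets the (5S) carbinol by catalyst control.

Step 4
Reactants: 5 methyl (2E,5S,6E)-8-silyloxy-5-hydroxy-3,7-dimethylocta-2,6-dienoate
Product: 6 bis-silyl ether ester
Conditions: TBSCl, imidazole, DMF, rt
Reagents that add atoms: tert-butyldimethylsilyl chloride, CC(C)(C)[Si](C)(C)Cl
Why: Standard silylation of the secondary allylic alcohol masks the future C1 oxygen through the ketene and organometallic steps.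

Step 5
Reactants: 6 bis-silyl ether ester
Product: 7 bis-silyl ether acid
Conditions: LiOH, THF/MeOH/H2O, 40 °C; then 1 M HCl to pH 4 at 0 °C
Reagents that add atoms: lithium hydroxide, [Li+].[OH-]
Why: Saponification of the conjugated methyl ester should leave the silyl ethers and both alkene geometries untouched.

Step 6
Reactants: 7 bis-silyl ether acid
Product: 10 bicyclic cyclobutanone (2-methylidenebicyclo[3.1.1]heptan-6-one core), via acid chloride 8 (not isolated), via vinylketene 9 (not isolated)
Conditions: 1-chloro-N,N,2-trimethylprop-1-en-1-amine, CH2Cl2, 0 °C; then syringe-pump addition to Et3N, toluene, 110 °C (0.005 M)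
Reagents that add atoms: none
Why: Amine deprotonation of the acyl chloride at the cis C3-methyl should give the cross-conjugated vinylketene, which adds across the trisubstituted alkene in a crossed intramolecular ketene–alkene [2+2] (carbonyl carbon to the less substituted alkene carbon); the E-alkene puts the C7 methyl syn to the three-carbon bridge, and A(1,3) strain from that methyl turns the C–H of the silyloxy carbon inward, so the silyloxy group ends on the carbonyl-bridge side and the (5S) centre fixes both bridgeheads and C7.

Step 7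
Reactants: 10 bicyclic cyclobutanone
Product: 11 alkylidene nitrile
Conditions: (EtO)2P(O)CH2CN, NaH, THF, 0 °C to rt
Reagents that add atoms: diethyl (cyanomethyl)phosphonate, CCOP(=O)(CC#N)OCC
Why: Horner–Wadsworth–Emmons olefination by a small, reactive phosphonate anion should succeed on the strained cyclobutanone, which cannot enolise (both α-carbons are bridgeheads); the alkene geometry is of no consequence.

Step 8
Reactants: 11 alkylidene nitrile
Product: 12 saturated nitrile (cyanomethyl arm cis to the CH2OSi arm)
Conditions: Cu(OAc)2 (5 mol%), Xantphos (5 mol%), (EtO)2MeSiH, t-BuOH, toluene, rt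
Reagents that add atoms: none
Why: Copper hydride (monovalent copper) conjugate reduction should deliver hydride to C6 from the open face beside the three-carbon bridge, because the other face is blocked by the C7 CH2OSi arm, so the new arm ends cis to that arm; the isolated methylidene is not a substrate for this polar two-electron reduction.

Step 9
Reactants: 12 saturated nitrile
Product: 14 gem-dimethyl nitrile, via monomethyl nitrile 13 (not isolated)
Conditions: LiN(i-Pr)2, THF, −78 °C, MeI; then a second charge of LiN(i-Pr)2, DMPU and MeI, −78 to 0 °C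
Reagents that add atoms: iodomethane, CI
Why: Two successive nitrile-anion methylations build the quaternary C6 of the target; the small, linear nitrile anion is well suited to forming a quaternary carbon next to the crowded cyclobutane.

Step 10
Reactants: 14 gem-dimethyl nitrile
Product: 16 methyl ketone, via ketimine 15 (not isolated)
Conditions: MeLi, Et2O, 0 °C to rt; then AcOH/NaOAc buffer (pH 5), THF/H2O, rt
Reagents that add atoms: methyllithium, [Li]C; water, O
Why: Methyllithium should add once to the tertiary nitrile (the N-lithio ketimine resists a second addition), and buffered hydrolysis of the ketimine gives the ketone without exposing the acid-sensitive methylidene-bicycloheptane and the silyl ethers to strong acid.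

Step 11
Reactants: 16 methyl ketone
Product: 17 keto diol
Conditions: Bu4NF, THF, rt to 40 °C
Reagents that add atoms: none
Why: Fluoride cleaves both silyl ethers under non-acidic conditions that the skeleton tolerates.

Step 12
Reactants: 17 keto diol
Product: 19 enone keto aldehyde, via deconjugated keto aldehyde 18 (not isolated)
Conditions: Dess–Martin periodinane (2.5 equiv), NaHCO3, CH2Cl2, 0 °C to rt; then Et3N (0.2 equiv), rt
Reagents that add atoms: none
Why: Dess–Martin oxidation of both carbinols gives the formyl group and a β,γ-unsaturated ketone, whose doubly activated ring methylene is enolised by the amine so that the exocyclic alkene moves into conjugation as the 4-methyl enone; the far less acidic acetyl group should not be enolised by triethylamine.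

Step 13
Reactants: 19 enone keto aldehyde
Product: 20 (4R,5S,9R,10R,11R)-9-hydroxylongipin-2-ene-1,7-dione
Conditions: LaLi3(binaphthoxide)3 (10 mol%, whichever antipode gives the (9R)-alcohol), KN(SiMe3)2 (9 mol%), H2O (20 mol%), THF (0.02 M), −20 °C
Reagents that add atoms: none
Why: Proposed new method: the LaLi3 binaphthoxide/KOH catalyst should deprotonate the only enolisable site that can reach the aldehyde (the acetyl methyl, future C8; C6 is quaternary, the formyl group has no α-hydrogen, and the dienolate of the enone cannot reach C9) while its lanthanum centre binds the formyl oxygen, so that the enolate adds to the Re face of C9 and the aldolate is protonated on turnover; the closest known reaction type is the intermolecular direct catalytic asymmetric aldol addition of methyl ketones to α-quaternary aldehydes with this heterobimetallic catalyst, together with base-mediated keto aldehyde aldol closures of seven-membered rings. The seven-membered ring, and with it the bicyclo[4.1.1]octane unit, closes in a 7-(enolendo)-exo-trig mode, helped by the two arms being held cis on one face of the cyclobutane. The one new stereocentre, C9, is set by the catalyst: the substrate is nearly mirror-symmetric about the plane through C5, C10 and the two arms, so the two C9-epimeric transition states are quasi-enantiomeric, the substrate offers almost no bias, and reagent control is both necessary and unopposed. The step needs chemoselective enolisation (secured by the structure as described), 9α facial selectivity (secured by the catalyst antipode), and suppression of dehydration and retro-aldol (low temperature, weakly basic catalyst, relief of the cis-arm repulsion in the closed form).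

Step 14
Reactants: 20 (4R,5S,9R,10R,11R)-9-hydroxylongipin-2-ene-1,7-dione
Product: 21 7β-hydroxy-9α-(4-nitrobenzoyloxy)longipin-2-en-1-one
Conditions: 4-O2NC6H4CHO (4 equiv), SmI2 (30 mol%), THF, −10 °C
Reagents that add atoms: 4-nitrobenzaldehyde, O=Cc1ccc(cc1)[N+](=O)[O-]
Why: In this Evans–Tishchenko reduction the samarium-bound hemiacetal formed at the C9 oxygen should pass its hydride to the C7 carbonyl from the face of that oxygen, giving the 7β-alcohol trans to the 9α-oxygen (1,3-anti) and leaving C9 as the 4-nitrobenzoate, so the two oxygens are differentiated and the enone is not touched.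

Step 15
Reactants: 21 7β-hydroxy-9α-(4-nitrobenzoyloxy)longipin-2-en-1-one
Product: 22 7β-methacryloyloxy-9α-(4-nitrobenzoyloxy)longipin-2-en-1-one
Conditions: methacrylic anhydride, DMAP, Et3N, BHT (trace), CH2Cl2, 35 °C
Reagents that add atoms: methacrylic anhydride, CC(=C)C(=O)OC(=O)C(C)=C
Why: DMAP-catalysed acylation of the only free hydroxyl installs the methacrylate at C7 with retention.

Step 16
Reactants: 22 7β-methacryloyloxy-9α-(4-nitrobenzoyloxy)longipin-2-en-1-one
Product: 23 9α-hydroxy-7β-methacryloyloxylongipin-2-en-1-one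
Conditions: K2CO3 (0.2 equiv), MeOH/THF, 0 °C
Reagents that add atoms: none
Why: The electron-poor 4-nitrobenzoate should undergo methanolysis much faster than the conjugated, neopentyl methacrylate, and the trans-1,3 relationship of the two oxygens on the ring disfavours acyl migration.

Step 17
Reactants: 23 9α-hydroxy-7β-methacryloyloxylongipin-2-en-1-one
Product: 24 (4R,5S,7R,9R,10R,11R)-9-angeloyloxy-7-methacryloyloxylongipin-2-en-1-one (target)
Conditions: angelic acid, 2,4,6-trichlorobenzoyl chloride, Et3N, toluene, rt; then 23, 80 °C (no DMAP)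
Reagents that add atoms: angelic acid, C/C=C(/C)C(O)=O
Why: Yamaguchi esterification through the preformed mixed anhydride acylates the hindered C9 alcohol with retention, and leaving out nucleophilic catalysts should avoid Z-to-E isomerisation of the angelate to the tiglate.

**Compound list**

1 | 1-[(tert-butyldimethylsilyl)oxy]propan-2-one | CC(=O)CO[Si](C)(C)C(C)(C)C | starting material
2 | (E)-4-[(tert-butyldimethylsilyl)oxy]-3-methylbut-2-enal | CC(C)(C)[Si](C)(C)OC/C(C)=C/C=O | intermediate
3 | methyl 3-methylbut-2-enoate | COC(=O)C=C(C)C | starting material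
4 | tert-butyl[(1-methoxy-3-methylbuta-1,3-dien-1-yl)oxy]dimethylsilane (ketene acetal geometry not defined, used as the mixture) | COC(O[Si](C)(C)C(C)(C)C)=CC(C)=C | intermediate
5 | methyl (2E,5S,6E)-8-[(tert-butyldimethylsilyl)oxy]-5-hydroxy-3,7-dimethylocta-2,6-dienoate | COC(=O)/C=C(\C)C[C@H](O)/C=C(\C)CO[Si](C)(C)C(C)(C)C | intermediate
6 | methyl (2E,5S,6E)-5,8-bis[(tert-butyldimethylsilyl)oxy]-3,7-dimethylocta-2,6-dienoate | COC(=O)/C=C(\C)C[C@H](O[Si](C)(C)C(C)(C)C)/C=C(\C)CO[Si](C)(C)C(C)(C)C | intermediate
7 | (2E,5S,6E)-5,8-bis[(tert-butyldimethylsilyl)oxy]-3,7-dimethylocta-2,6-dienoic acid | OC(=O)/C=C(\C)C[C@H](O[Si](C)(C)C(C)(C)C)/C=C(\C)CO[Si](C)(C)C(C)(C)C | intermediate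
8 | (2E,5S,6E)-5,8-bis[(tert-butyldimethylsilyl)oxy]-3,7-dimethylocta-2,6-dienoyl chloride | ClC(=O)/C=C(\C)C[C@H](O[Si](C)(C)C(C)(C)C)/C=C(\C)CO[Si](C)(C)C(C)(C)C | intermediate
9 | (5S,6E)-5,8-bis[(tert-butyldimethylsilyl)oxy]-7-methyl-3-methylideneocta-1,6-dien-1-one (vinylketene) | O=C=CC(=C)C[C@H](O[Si](C)(C)C(C)(C)C)/C=C(\C)CO[Si](C)(C)C(C)(C)C | intermediate
10 | 4-[(tert-butyldimethylsilyl)oxy]-7-{[(tert-butyldimethylsilyl)oxy]methyl}-7-methyl-2-methylidenebicyclo[3.1.1]heptan-6-one; 7-methyl syn to the C2–C4 bridge, 4-silyloxy on the C6 side of that bridge | CC(C)(C)[Si](C)(C)OC[C@@]1(C)[C@@H]2[C@@H](O[Si](C)(C)C(C)(C)C)CC(=C)[C@H]1C2=O | intermediate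
11 | 2-[4-silyloxy-7-(silyloxymethyl)-7-methyl-2-methylidenebicyclo[3.1.1]heptan-6-ylidene]acetonitrile (silyl = tert-butyldimethylsilyl; ring configuration as in 10; exocyclic alkene geometry not defined) | CC(C)(C)[Si](C)(C)OC[C@@]1(C)[C@@H]2[C@@H](O[Si](C)(C)C(C)(C)C)CC(=C)[C@H]1C2=CC#N | intermediate
12 | 2-[4-silyloxy-7-(silyloxymethyl)-7-methyl-2-methylidenebicyclo[3.1.1]heptan-6-yl]acetonitrile; C6 cyanomethyl anti to the C2–C4 bridge and cis to the C7 silyloxymethyl arm | CC(C)(C)[Si](C)(C)OC[C@@]1(C)[C@@H]2[C@@H](O[Si](C)(C)C(C)(C)C)CC(=C)[C@H]1[C@@H]2CC#N | intermediate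
13 | 2-[bicyclic unit of 12]propanenitrile (both epimers at the nitrile-bearing carbon) | CC(C)(C)[Si](C)(C)OC[C@@]1(C)[C@@H]2[C@@H](O[Si](C)(C)C(C)(C)C)CC(=C)[C@H]1[C@@H]2C(C)C#N | intermediate
14 | 2-methyl-2-[bicyclic unit of 12]propanenitrile | CC(C)(C)[Si](C)(C)OC[C@@]1(C)[C@@H]2[C@@H](O[Si](C)(C)C(C)(C)C)CC(=C)[C@H]1[C@@H]2C(C)(C)C#N | intermediate
15 | 3-methyl-3-[bicyclic unit of 12]butan-2-imine | CC(C)(C)[Si](C)(C)OC[C@@]1(C)[C@@H]2[C@@H](O[Si](C)(C)C(C)(C)C)CC(=C)[C@H]1[C@@H]2C(C)(C)C(C)=N | intermediate
16 | 3-methyl-3-[4-silyloxy-7-(silyloxymethyl)-7-methyl-2-methylidenebicyclo[3.1.1]heptan-6-yl]butan-2-one (configuration as in 12) | CC(C)(C)[Si](C)(C)OC[C@@]1(C)[C@@H]2[C@@H](O[Si](C)(C)C(C)(C)C)CC(=C)[C@H]1[C@@H]2C(C)(C)C(C)=O | intermediate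
17 | 3-[4-hydroxy-7-(hydroxymethyl)-7-methyl-2-methylidenebicyclo[3.1.1]heptan-6-yl]-3-methylbutan-2-one (configuration as in 12) | OC[C@@]1(C)[C@@H]2[C@@H](O)CC(=C)[C@H]1[C@@H]2C(C)(C)C(C)=O | intermediate
18 | 6-methyl-7-(2-methyl-3-oxobutan-2-yl)-4-methylidene-2-oxobicyclo[3.1.1]heptane-6-carbaldehyde; 6-methyl syn to the C2–C4 bridge, formyl and C7 side chain anti to it and cis to each other | O=C[C@@]1(C)[C@@H]2C(=O)CC(=C)[C@H]1[C@@H]2C(C)(C)C(C)=O | intermediate
19 | 4,6-dimethyl-7-(2-methyl-3-oxobutan-2-yl)-2-oxobicyclo[3.1.1]hept-3-ene-6-carbaldehyde; 6-methyl syn to the enone bridge, formyl and C7 side chain anti to it and cis to each other | O=C[C@@]1(C)[C@@H]2C(=O)C=C(C)[C@H]1[C@@H]2C(C)(C)C(C)=O | intermediate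
20 | (4R,5S,9R,10R,11R)-9-hydroxylongipin-2-ene-1,7-dione (9α-OH) | O=C1C[C@@H](O)[C@@]2(C)[C@@H]3C(=O)C=C(C)[C@H]2[C@@H]3C1(C)C | intermediate
21 | (4R,5S,7R,9R,10R,11R)-7-hydroxy-1-oxolongipin-2-en-9-yl 4-nitrobenzoate (7β-OH, 9α-ester) | O[C@@H]1C[C@@H](OC(=O)c4ccc(cc4)[N+](=O)[O-])[C@@]2(C)[C@@H]3C(=O)C=C(C)[C@H]2[C@@H]3C1(C)C | intermediate
22 | (4R,5S,7R,9R,10R,11R)-7-(2-methylprop-2-enoyloxy)-1-oxolongipin-2-en-9-yl 4-nitrobenzoate | C=C(C)C(=O)O[C@@H]1C[C@@H](OC(=O)c4ccc(cc4)[N+](=O)[O-])[C@@]2(C)[C@@H]3C(=O)C=C(C)[C@H]2[C@@H]3C1(C)C | intermediate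
23 | (4R,5S,7R,9R,10R,11R)-9-hydroxy-1-oxolongipin-2-en-7-yl 2-methylprop-2-enoate | C=C(C)C(=O)O[C@@H]1C[C@@H](O)[C@@]2(C)[C@@H]3C(=O)C=C(C)[C@H]2[C@@H]3C1(C)C | intermediate
24 | (4R,5S,7R,9R,10R,11R)-9-[(Z)-2-methylbut-2-enoyloxy]-7-(2-methylprop-2-enoyloxy)longipin-2-en-1-one (7β-methacrylate, 9α-angelate) | C=C(C)C(=O)O[C@@H]1C[C@@H](OC(=O)/C(C)=C\C)[C@@]2(C)[C@@H]3C(=O)C=C(C)[C@H]2[C@@H]3C1(C)C | target

**Step count and risks**

Total steps: 17. Longest linear sequence: 16 steps (1 through steps 1 and 3–17); step 2 is a one-step side branch.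

Steps most likely to fail:

Step 13 (proposed new method). The catalyst may fail to control the face of attack in the intramolecular setting, or an uncatalysed background closure, dehydration or retro-aldol may erode the 9α preference. The fallback sets out from 19 and comes back at 20 using known chemistry. Compound 19 would be cyclised and dehydrated with simple base (KOH, MeOH, 40 °C), where both C9 epimers converge on longipina-2,8-diene-1,7-dione F1. A copper-catalysed enantioselective conjugate borylation of the less substituted C8=C9 enone (CuCl, NaOt-Bu, a Josiphos ligand, B2pin2, MeOH, THF; the trisubstituted C2=C3 enone should be inert) would then give 9α-(4,4,5,5-tetramethyl-1,3,2-dioxaborolan-2-yl)longipin-2-ene-1,7-dione F2. Stereoretentive oxidation (NaBO3, THF/H2O) returns to 20.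

Step 6. Ketene oligomerisation, sluggish cycloaddition to an alkene that carries two allylic oxygens, or incomplete facial control may defeat the thermal ketene route. The fallback sets out from 7 and comes back at 10. Acid 7 would be converted into (2E,5S,6E)-5,8-bis[(tert-butyldimethylsilyl)oxy]-N,N,3,7-tetramethylocta-2,6-dienamide F3 (EDC, HNMe2, CH2Cl2) and activated with Tf2O and 2,4,6-collidine in 1,2-dichloroethane at reflux. The more electrophilic vinylketeniminium ion should undergo the same crossed [2+2] to give the bicyclic N,N-dimethylcyclobutaniminium triflate F4, which is hydrolysed (aq. NaHCO3) to 10.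

Step 14. Hemiacetal formation at the hindered C9 carbinol may be slow, and the nitroarene may consume the samarium catalyst, so the Tishchenko transfer may stall. The fallback sets out from 20 and comes back at 24, one step shorter. Compound 20 would be reduced with Me4NBH(OAc)3 (AcOH/MeCN, −20 °C; the same intramolecular hydride delivery and the same anti outcome) to 7β,9α-dihydroxylongipin-2-en-1-one F5. Site-selective Yamaguchi angeloylation of the C9 hydroxyl would give 9α-angeloyloxy-7β-hydroxylongipin-2-en-1-one F6; the selectivity rests on C9–OH sitting beside the tied-back cyclobutane carbon while C7–OH sits beside the free gem-dimethyl group, and is not assured. Methacryloylation as in step 15 would then give 24.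

Further compounds
F1 | step 13 | longipina-2,8-diene-1,7-dione (ring configuration as in 19) | O=C1C=C[C@@]2(C)[C@@H]3C(=O)C=C(C)[C@H]2[C@@H]3C1(C)C
F2 | step 13 | 9α-(4,4,5,5-tetramethyl-1,3,2-dioxaborolan-2-yl)longipin-2-ene-1,7-dione | O=C1C[C@@H](B4OC(C)(C)C(C)(C)O4)[C@@]2(C)[C@@H]3C(=O)C=C(C)[C@H]2[C@@H]3C1(C)C
F3 | step 6 | (2E,5S,6E)-5,8-bis[(tert-butyldimethylsilyl)oxy]-N,N,3,7-tetramethylocta-2,6-dienamide | CN(C)C(=O)/C=C(\C)C[C@H](O[Si](C)(C)C(C)(C)C)/C=C(\C)CO[Si](C)(C)C(C)(C)C
F4 | step 6 | N,N-dimethyliminium triflate of ketone 10 (iminium carbon at C6 of the bicycle) | CC(C)(C)[Si](C)(C)OC[C@@]1(C)[C@@H]2[C@@H](O[Si](C)(C)C(C)(C)C)CC(=C)[C@H]1C2=[N+](C)C.[O-]S(=O)(=O)C(F)(F)F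
F5 | step 14 | (4R,5S,7R,9R,10R,11R)-7,9-dihydroxylongipin-2-en-1-one (7β,9α-diol) | O[C@@H]1C[C@@H](O)[C@@]2(C)[C@@H]3C(=O)C=C(C)[C@H]2[C@@H]3C1(C)C
F6 | step 14 | (4R,5S,7R,9R,10R,11R)-7-hydroxy-1-oxolongipin-2-en-9-yl (Z)-2-methylbut-2-enoate | O[C@@H]1C[C@@H](OC(=O)/C(C)=C\C)[C@@]2(C)[C@@H]3C(=O)C=C(C)[C@H]2[C@@H]3C1(C)C
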